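**Retrosynthetic overview**
1. Target 17 comes from primary alcohol 13 (catechol masked as two aryl TBS ethers) by O-sulfation, then fluoride desilylation and acidification.
2. Alcohol 13 comes from arylacetic acid 9 by demethylation, esterification, silylation and ester reduction.
3. Acid 9 comes from nitroalkene 7 by conjugate reduction and oxidative nitro-to-carboxyl conversion. The key C–C bond (ArCH–CH2NO2) is made by the Henry nitroaldol condensation of aldehyde 4 with nitromethane 5.
4. Aldehyde 4 comes from vanillin 1 by two regioselective brominations and O-methylation.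
5. No ring is formed: the benzene ring is carried intact from vanillin.

Assumption: the target has no stereocentre and no stereogenic double bond, so there is no enantiomer to control; it is made as the free hydrogen sulfate exactly as drawn.

**Route**

Step 1
Reactants: 1 vanillin (4-hydroxy-3-methoxybenzaldehyde)
Product: 2 3-bromo-4-hydroxy-5-methoxybenzaldehyde (5-bromovanillin)
Conditions: Br2 (1.05 equiv), AcOH, rt
Reagents that add atoms: bromine, BrBr
Why: Electrophilic aromatic bromination; the free phenol directs ortho/para and C5 is its only open position (para carries CHO, the other ortho carries OMe), so one monobromide forms.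

Step 2
Reactants: 2 3-bromo-4-hydroxy-5-methoxybenzaldehyde
Product: 3 2,3-dibromo-4-hydroxy-5-methoxybenzaldehyde (5,6-dibromovanillin)
Conditions: Br2 (1.3 equiv), Fe powder (5 mol%), AcOH, rt
Reagents that add atoms: bromine, BrBr
Why: Second electrophilic aromatic bromination with FeBr3 formed from Fe and Br2 as Lewis acid; of the two open positions the one para to the methoxy group is the more activated, which gives the adjacent 2,3-dibromo pattern.

Step 3
Reactants: 3 2,3-dibromo-4-hydroxy-5-methoxybenzaldehyde
Product: 4 2,3-dibromo-4,5-dimethoxybenzaldehyde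
Conditions: MeI (1.5 equiv), K2CO3 (2 equiv), DMF, rt to 40 °C
Reagents that add atoms: iodomethane, CI
Why: Williamson ether synthesis; the acidic bromine-flanked phenoxide is methylated by SN2 on MeI, which removes the acidic OH before the hydride and nitrite steps.

Step 4
Reactants: 4 2,3-dibromo-4,5-dimethoxybenzaldehyde; 5 nitromethane
Product: 7 (E)-1,2-dibromo-3,4-dimethoxy-5-(2-nitrovinyl)benzene, via nitroaldol adduct 6 (not isolated)
Conditions: MeNO2 (5 equiv), NH4OAc, AcOH, 100 °C
Reagents that add atoms: none
Why: Henry (nitroaldol) reaction; the nitronate of nitromethane adds to the aldehyde carbonyl in an intermolecular aldol-type addition that makes the new C–C bond, and the racemic β-nitro alcohol 6 loses water to the conjugated, thermodynamically favoured E-nitroalkene.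

Step 5
Reactants: 7 (E)-1,2-dibromo-3,4-dimethoxy-5-(2-nitrovinyl)benzene
Product: 8 1,2-dibromo-3,4-dimethoxy-5-(2-nitroethyl)benzene
Conditions: NaBH4 (2.5 equiv), silica gel, CHCl3/i-PrOH (4:1), rt
Reagents that add atoms: none
Why: Conjugate hydride addition to the nitroalkene gives the nitronate, which is protonated to the nitroalkane; silica gel suppresses Michael dimerisation and aryl bromides are inert to NaBH4.

Step 6
Reactants: 8 1,2-dibromo-3,4-dimethoxy-5-(2-nitroethyl)benzene
Product: 9 2-(2,3-dibromo-4,5-dimethoxyphenyl)acetic acid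
Conditions: NaNO2 (3 equiv), AcOH (10 equiv), DMSO, 35 °C
Reagents that add atoms: water, O
Why: Nef-type oxidative conversion of a primary nitroalkane; nitrosation of the nitronate gives a nitrolic acid that loses nitrite to a nitrile oxide, which is hydrated to the hydroxamic acid and cleaved by a second nitrosation to the carboxylic acid, leaving the aryl bromides and methyl ethers untouched.

Step 7
Reactants: 9 2-(2,3-dibromo-4,5-dimethoxyphenyl)acetic acid
Product: 10 2-(2,3-dibromo-4,5-dihydroxyphenyl)acetic acid
Conditions: BBr3 (4 equiv), CH2Cl2, −78 °C to rt; then H2O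
Reagents that add atoms: none
Why: Lewis-acid aryl methyl ether cleavage; BBr3 coordinates each ether oxygen and bromide removes the methyl group by SN2, the carboxylic acid and aryl bromides are stable, and water hydrolyses the aryl borate to the catechol.

Step 8
Reactants: 10 2-(2,3-dibromo-4,5-dihydroxyphenyl)acetic acid
Product: 11 methyl 2-(2,3-dibromo-4,5-dihydroxyphenyl)acetate
Conditions: MeOH, H2SO4 (cat.), reflux
Reagents that add atoms: methanol, CO
Why: Fischer esterification; the acidic medium keeps the catechol from air oxidation and the ester allows a clean hydride reduction after silylation.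

Step 9
Reactants: 11 methyl 2-(2,3-dibromo-4,5-dihydroxyphenyl)acetate
Product: 12 methyl 2-[2,3-dibromo-4,5-bis(tert-butyldimethylsilyloxy)phenyl]acetate
Conditions: TBSCl (2.6 equiv), imidazole (5 equiv), DMAP (cat.), DMF, rt
Reagents that add atoms: tert-butyldimethylsilyl chloride, CC(C)(C)[Si](C)(C)Cl
Why: Silyl ether formation on both phenols; aryl TBS ethers tolerate hydride reduction and SO3·pyridine and are later removed by fluoride without harming a sulfate ester or the C–Br bonds.

Step 10
Reactants: 12 methyl 2-[2,3-dibromo-4,5-bis(tert-butyldimethylsilyloxy)phenyl]acetate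
Product: 13 2-[2,3-dibromo-4,5-bis(tert-butyldimethylsilyloxy)phenyl]ethanol
Conditions: i-Bu2AlH (2.5 equiv), CH2Cl2, −78 °C to 0 °C; aq. KNaC4H4O6 work-up
Reagents that add atoms: none
Why: Ester reduction by an aluminium hydride (two hydride transfers through the aldehyde) gives the primary alcohol; aryl silyl ethers and aryl bromides survive at low temperature.

Step 11
Reactants: 13 2-[2,3-dibromo-4,5-bis(tert-butyldimethylsilyloxy)phenyl]ethanol
Product: 15 sodium 2-[2,3-dibromo-4,5-bis(tert-butyldimethylsilyloxy)phenyl]ethyl sulfate, via pyridinium sulfate salt 14 (not isolated)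
Conditions: SO3·pyridine (3 equiv), pyridine, rt; then aq. NaHCO3
Reagents that add atoms: sulfur trioxide–pyridine complex, O=S(=O)([O-])[n+]1ccccc1; sodium hydrogen carbonate, [Na+].OC(=O)[O-]
Why: O-Sulfation; the only free hydroxyl attacks the SO3 of the pyridine complex to give the pyridinium alkyl sulfate, which is exchanged to the sodium salt on bicarbonate work-up, and no aryl sulfate can form because both phenols are blocked.

Step 12
Reactants: 15 sodium 2-[2,3-dibromo-4,5-bis(tert-butyldimethylsilyloxy)phenyl]ethyl sulfate
Product: 17 2-(2,3-dibromo-4,5-dihydroxyphenyl)ethyl hydrogen sulfate, via desilylated sodium salt 16 (not isolated)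
Conditions: KHF2 (3 equiv), MeOH, rt; then aq. HCl to pH 1, C18 desalting (dilute HCl, then MeOH/H2O), lyophilise cold
Reagents that add atoms: none
Why: Fluoride-mediated desilylation; bifluoride cleaves the aryl O–Si bonds under near-neutral conditions that spare the alkyl sulfate monoester and the C–Br bonds, and acidification with reversed-phase desalting turns the sodium salt into the free hydrogen sulfate.

**Compound list**

1 | vanillin (4-hydroxy-3-methoxybenzaldehyde) | COc1cc(C=O)ccc1O | starting material
2 | 3-bromo-4-hydroxy-5-methoxybenzaldehyde (5-bromovanillin) | COc1cc(C=O)cc(Br)c1O | intermediate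
3 | 2,3-dibromo-4-hydroxy-5-methoxybenzaldehyde (5,6-dibromovanillin) | COc1cc(C=O)c(Br)c(Br)c1O | intermediate
4 | 2,3-dibromo-4,5-dimethoxybenzaldehyde | COc1cc(C=O)c(Br)c(Br)c1OC | intermediate
5 | nitromethane | C[N+](=O)[O-] | starting material
6 | 1-(2,3-dibromo-4,5-dimethoxyphenyl)-2-nitroethanol, racemic nitroaldol adduct, not isolated | COc1cc(C(O)C[N+](=O)[O-])c(Br)c(Br)c1OC | intermediate
7 | (E)-1,2-dibromo-3,4-dimethoxy-5-(2-nitrovinyl)benzene | COc1cc(/C=C/[N+](=O)[O-])c(Br)c(Br)c1OC | intermediate
8 | 1,2-dibromo-3,4-dimethoxy-5-(2-nitroethyl)benzene | COc1cc(CC[N+](=O)[O-])c(Br)c(Br)c1OC | intermediate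
9 | 2-(2,3-dibromo-4,5-dimethoxyphenyl)acetic acid | COc1cc(CC(=O)O)c(Br)c(Br)c1OC | intermediate
10 | 2-(2,3-dibromo-4,5-dihydroxyphenyl)acetic acid | O=C(O)Cc1cc(O)c(O)c(Br)c1Br | intermediate
11 | methyl 2-(2,3-dibromo-4,5-dihydroxyphenyl)acetate | COC(=O)Cc1cc(O)c(O)c(Br)c1Br | intermediate
12 | methyl 2-[2,3-dibromo-4,5-bis(tert-butyldimethylsilyloxy)phenyl]acetate | COC(=O)Cc1cc(O[Si](C)(C)C(C)(C)C)c(O[Si](C)(C)C(C)(C)C)c(Br)c1Br | intermediate
13 | 2-[2,3-dibromo-4,5-bis(tert-butyldimethylsilyloxy)phenyl]ethanol | OCCc1cc(O[Si](C)(C)C(C)(C)C)c(O[Si](C)(C)C(C)(C)C)c(Br)c1Br | intermediate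
14 | pyridinium 2-[2,3-dibromo-4,5-bis(tert-butyldimethylsilyloxy)phenyl]ethyl sulfate, not isolated | [O-]S(=O)(=O)OCCc1cc(O[Si](C)(C)C(C)(C)C)c(O[Si](C)(C)C(C)(C)C)c(Br)c1Br.c1cc[nH+]cc1 | intermediate
15 | sodium 2-[2,3-dibromo-4,5-bis(tert-butyldimethylsilyloxy)phenyl]ethyl sulfate | [Na+].[O-]S(=O)(=O)OCCc1cc(O[Si](C)(C)C(C)(C)C)c(O[Si](C)(C)C(C)(C)C)c(Br)c1Br | intermediate
16 | sodium 2-(2,3-dibromo-4,5-dihydroxyphenyl)ethyl sulfate, not isolated | [Na+].[O-]S(=O)(=O)OCCc1cc(O)c(O)c(Br)c1Br | intermediate
17 | 2-(2,3-dibromo-4,5-dihydroxyphenyl)ethyl hydrogen sulfate | O=S(=O)(O)OCCc1cc(O)c(O)c(Br)c1Br | target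

**Step count and risks**

Total step count: 12. Longest linear sequence: 12 (fully linear from vanillin; nitromethane is bought).

Steps most likely to fail:

Step 2 (regiochemistry of the second bromination). The fallback sets out from 1 and comes back at 3, and it reverses the order in which the two bromines are introduced. Vanillin 1 is acetylated (Ac2O, pyridine, rt) to 4-formyl-2-methoxyphenyl acetate F1. With the phenol masked, the methoxy group controls bromination (Br2, NaOAc, AcOH, rt) and gives the para-to-methoxy bromide 5-bromo-4-formyl-2-methoxyphenyl acetate F2. Hydrolysis (aq. NaOH, then HCl) frees 2-bromo-4-hydroxy-5-methoxybenzaldehyde F3. The free phenol then directs Br2 in AcOH into its single open ortho position to give 3.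

Step 6 (direct nitro-to-carboxyl oxidation). The fallback sets out from 4 and comes back at 9, and it replaces the nitro chemistry by an azlactone homologation. Aldehyde 4 is condensed with N-acetylglycine (Ac2O, NaOAc, 100 °C; Erlenmeyer–Plöchl, a Perkin-type aldol condensation) to (Z)-4-(2,3-dibromo-4,5-dimethoxybenzylidene)-2-methyloxazol-5(4H)-one F4. Boiling 10% aq. NaOH opens the ring to (Z)-2-acetamido-3-(2,3-dibromo-4,5-dimethoxyphenyl)acrylic acid F5 and hydrolyses this enamide in the same flask to 3-(2,3-dibromo-4,5-dimethoxyphenyl)-2-oxopropanoic acid F6. H2O2 in cold aq. NaOH then decarboxylates the α-keto acid oxidatively to 9.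

Step 12 (desilylation next to a sulfate monoester, and isolation of the free acid, which should be kept cold because it can autocatalyse its own hydrolysis). The fallback sets out from 10 and comes back at 17, and it drops phenol protection altogether. Acid 10 is reduced with BH3·THF (excess, 0 °C to rt, MeOH quench) to 2-(2,3-dibromo-4,5-dihydroxyphenyl)ethanol F7. F7 is then sulfated chemoselectively at the aliphatic hydroxyl with H2SO4 (1 equiv) and dicyclohexylcarbodiimide in DMF at 0 °C, conditions under which phenols react much more slowly than primary alcohols. Dicyclohexylurea is filtered off and 17 is obtained directly as the free acid.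

**Further compounds**

F1 | step 2 | 4-formyl-2-methoxyphenyl acetate (vanillin acetate) | COc1cc(C=O)ccc1OC(C)=O
F2 | step 2 | 5-bromo-4-formyl-2-methoxyphenyl acetate | COc1cc(C=O)c(Br)cc1OC(C)=O
F3 | step 2 | 2-bromo-4-hydroxy-5-methoxybenzaldehyde (6-bromovanillin) | COc1cc(C=O)c(Br)cc1O
F4 | step 6 | (Z)-4-(2,3-dibromo-4,5-dimethoxybenzylidene)-2-methyloxazol-5(4H)-one | CC1=N/C(=C\c2cc(OC)c(OC)c(Br)c2Br)C(=O)O1
F5 | step 6 | (Z)-2-acetamido-3-(2,3-dibromo-4,5-dimethoxyphenyl)acrylic acid | CC(=O)N/C(=C\c1cc(OC)c(OC)c(Br)c1Br)C(=O)O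
F6 | step 6 | 3-(2,3-dibromo-4,5-dimethoxyphenyl)-2-oxopropanoic acid | COc1cc(CC(=O)C(=O)O)c(Br)c(Br)c1OC
F7 | step 12 | 2-(2,3-dibromo-4,5-dihydroxyphenyl)ethanol | OCCc1cc(O)c(O)c(Br)c1Br
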